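Readings and results come from a simulation from invented constants.

Look for what stays the same when the charge changes: in the oak and birch runs, that is the product made per minute, counted in absolute units.

common to all: partner 46.8 mM; free catalyst 36 µM

| flask | starting material | scavenger | remark | time |
|---|---|---|---|---|
| oak | 17 mM (fed, over 8.0 min) | 31.2 mM | run made earlier |  |
| birch | 13 mM (fed, over 8.0 min) | 31.2 mM | run made earlier |  |
| Monday's | 26 mM (fed, over 8.0 min) | 31.0 mM |  | 2.0 h |
| Friday's | 26 mM (fed, over 8.0 min) | 62.0 mM |  | 2.0 h |
| Thursday's | 26 mM (fed, over 8.0 min) | 120 mM |  | 2.0 h |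

| run | time / min | starting material / % | product / % |
|---|---|---|---|
| oak | 1.33 | 16.2 | 0.2 |
| oak | 4.00 | 49.8 | 0.7 |
| oak | 6.00 | 73.6 | 0.8 |
| oak | 10.0 | 97.2 | 1.9 |
| oak | 15.0 | 96.2 | 3.4 |
| oak | 20.0 | 95.4 | 4.9 |
| oak | 25.0 | 93.6 | 5.9 |
| birch | 2.00 | 25.0 | 0.4 |
| birch | 3.00 | 36.6 | 0.6 |
| birch | 4.00 | 49.5 | 0.6 |
| birch | 6.00 | 73.5 | 1.5 |
| birch | 10.0 | 97.1 | 2.4 |
| birch | 15.0 | 95.4 | 4.2 |
| birch | 25.0 | 92.3 | 7.5 |

(readings scatter by 0.3 percentage points)

- the numbers in the tables scatter by 0.3 percentage points (one standard deviation)
- percentages count the whole charge, also what has not yet gone in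
- no earlier run changes the charge of scavenger; that part of a forecast is a guess

1. part of the starting material that has reacted at the end, Monday's
2. part of the starting material that has reacted at the end, Friday's
3. part of the starting material that has reacted at the end, Thursday's
4. what raising the concentration of scavenger from its lowest to its highest value here does to the part of the starting material that has reacted (changes below 5 percentage points count as none) (no change / it rises / it falls)

Take each slope after the feed, from the reading at 10.0 min to the one at 25.0 min, and convert percent to concentration: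

r(oak) = 0.0453 mM min⁻¹

r(birch) = 0.0442 mM min⁻¹

The charges differ by a factor 1.31, the slopes by 1.02, so treat the rate as zero order in starting material. Divide the mean slope by the catalyst charge c_C to get n, the turnover frequency: product formed per minute per catalyst charged.

n = 1.24 min⁻¹

Freeze n. Next find the lag L, the time at which the straight product line, run backward, meets zero, from the first reading after the feed in each run and their mean:

L = 2.91 min

Then, for charge c_A and time t, the part reacted Y, counted as product formed, is:

Y = n·c_C·(t − L)/c_A = 20.2 %

No earlier run varies the scavenger, so guess it flat; all three flasks then get Y.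

Now test the weak link, the frozen rate. The slopes were read with starting material near 15.9 mM in oak, and Y leaves 20.8 mM in Monday's, so the flask stays on the richer side of what was measured. The scatter of the readings puts one standard deviation of 0.00303 mM min⁻¹ on the mean slope, hence 1.4 percentage points on Y.

The forecast gives 20.2 %, 20.2 % and 20.2 %, with no change, guessing that the scavenger is “simply in excess and has no kinetic role”.

Monday's, Friday's and Thursday's each give 21.3 %, and the scavenger's whole range moves that by 0.012 points: no change.

    starting material + free catalyst → catalyst intermediate A (k = 8.10 M⁻¹ s⁻¹)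
    catalyst intermediate A ⇌ catalyst intermediate B (K = 0.330, k = 0.220 s⁻¹)
    partner + catalyst intermediate B ⇌ catalyst intermediate C (K = 16.0 M⁻¹, k = 19.0 M⁻¹ s⁻¹)
    catalyst intermediate C → catalyst intermediate D (k = 0.290 s⁻¹)
    catalyst intermediate D ⇌ released group + catalyst intermediate E (K = 0.730 M, k = 0.240 s⁻¹)
    catalyst intermediate E → free catalyst + product (k = 0.240 s⁻¹)
    partner + released group ⇌ idle adduct, settled at all times (K = 16.0 M⁻¹)
    scavenger + released group → scavenged by-product (k = 0.280 M⁻¹ s⁻¹)

In Monday's at 2.00 h, catalyst intermediate A, the resting state, holds 49.9 % of the catalyst, more than free catalyst at 12.4 %. Put the result back through the rule and n comes out at 1.32 min⁻¹. Run the frozen n on Monday's read at 8.0 h: it gives 82.1 %, while that flask stands at 73.0 %, with free catalyst at 24.1 %.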